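## Structural features

Manuifolin D is a (3R)-isoflavan: benzene ring A (C4a to C8a, hydroxyl on C7) is fused to the oxygen heterocycle ring C (O1, C2, C3, C4), and aryl ring B is attached through C1′ to C3. C3 is the only stereocentre, so no stereocentres stand next to each other. It is a tertiary benzylic C–H flanked by two methylenes (C2 on oxygen, C4 on ring A), with no carbonyl or neighbouring centre to direct it, so it must be set by a catalyst and then left alone. Ring B is 1,2,4,5-tetrasubstituted: a free 2′-hydroxyl, a 3-methylbut-2-enyl (prenyl) ether on O4′, and a 2-methylbut-3-en-2-yl (1,1-dimethylallyl) group on C5′, a quaternary benzylic carbon next to the prenyl ether.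

The fragile groups are the aryl prenyl ether (acid, heat, low-valent palladium or nickel), the two alkenes (no hydrogenation, ozonolysis or electrophilic halogen) and the electron-rich phenols. The 2′-oxygen can also close a six-membered aryl lactone onto any activated carboxyl group two carbons from C3. The real difficulty is the combination of an isolated stereocentre, an unfunctionalised C4 methylene and a ring B that rules out acid, hydrogenation and cationic ring closures. The key step exploits C4: a cation there would be bridged by the 2′,4′-dioxygenated ring B, so the C4–C4a bond is made from a primary C4 radical. That radical is released from a carboxyl carbon that earlier served as the acceptor handle for setting C3, and it is captured at nickel bound to C4a.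

## Logic of the disconnections

20 ⇒ 19. The two O–Si bonds on O7 and O2′ are cut. Both phenols must stay masked through every base, organometallic and carboxyl-activation step. The forward step must unmask them without acid or reduction, which fluoride does.

19 ⇒ 18. The C4–C4a bond is cut, opening ring C. The chroman becomes an acyclic aryl alkyl ether whose ring A is a plain bromoarene and whose C4 carries one extra, sacrificial carboxyl carbon. The forward step must trap a short-lived primary radical at nickel within the same molecule, and nickel must prefer the C–Br bond over the allylic C–O bond of ring B.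

18 ⇒ 15 + 16, and 15 ⇒ 14. The acyl–O bond to 16 and then the O–CH3 bond are cut; these are functional-group changes only. The sensitive activated ester is made last. The hydrolysis of 14 must spare two aryl silyl ethers, and the 2′-oxygen must stay silylated so that activation of 15 cannot lactonise.

14 ⇒ 10 + 13. The C3–C1′ bond is cut. This puts the formation of the only stereocentre into a catalytic enantioselective conjugate addition, with the future CO2 carbon as the activating group, and splits the molecule into two arenes of similar size. The forward step needs face control on an (E)-enoate, and transmetalation of a hindered, electron-rich arylboron faster than its protodeboronation. The C–Br bond of 13 must remain untouched.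

13 ⇒ 11 + 12, and 11 ⇒ 1. The O1–C2 ether bond and one O–Si bond are cut. The bromine of 1 already marks C4a. The forward steps need monosilylation at the unhindered hydroxyl and a clean SN2 reaction at the allylic bromide.

10 ⇒ 7. The C1′–B bond is cut back to a C–Br bond, which again comes from 1. The metalation must be cold and trapped at once, so that silicon does not move from oxygen to carbon and the prenyl ether is not deprotonated.

7 ⇒ 6 + 2, and 6 ⇒ 4 (through 5). The O4′–prenyl bond is cut, then the C5′–quaternary carbon bond by a retro-[3,3] shift. The 1,1-dimethylallyl group is the signature of a rearranged aryl prenyl ether, so 2 serves twice. The shift must go to C5′ and not to C3′, and the product must not react further at the temperature needed.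

4 ⇒ 3 ⇒ 1 + 2. One O–Si bond and one O–prenyl bond are cut. The only demand is mono-alkylation at the hydroxyl para to bromine.

## Other disconnections considered

Alternative 1: The cut runs through ring A (C4a–C5 and C8–C8a). Ring C survives as the (5R)-5-aryl six-membered lactone A2 (carbonyl = future C8a, α-carbon = future C4a), and C5 to C8 come from methyl vinyl ketone A3.
- Forward key step: the lithium enolate of A2 would add to A3 (C4a–C5). A potassium alkoxide would then send the methyl ketone enolate into the lactone carbonyl (C8–C8a), and mild acid would re-close the enol ether to the bicyclic vinylogous ester A1 (either C4a epimer). Dehydrogenation to the C7 phenol and desilylation would follow.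
- In favour: it is two-electron carbonyl chemistry throughout, with no aryl halide, no electrolysis and no low-valent nickel near the prenyl ether. The oxygen pattern of ring A arises without a regiochemical question. On these points it is the equal or the better of the chosen plan.
- Against: A2 has its aryl group β to the ring oxygen, not β to the carbonyl, so conjugate arylation of an unsaturated lactone cannot give it and A2 needs its own enantioselective route. The final oxidation of a cyclohexenone to a phenol must be done beside two alkenes, an allylic ether and an electron-rich arene, which are what dehydrogenation reagents attack.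
- Comparison: on structure the key step builds more (one ring, two bonds, against one ring, one bond) and is the better. On mechanism the chosen plan is gentler to ring B, being reductive and neutral. On step count the alternative should be longer, because A2 needs a multi-step preparation and an aromatisation is added at the end.

Alternative 2: Three bonds of ring A are cut at once (C4a–C8a, C5–C6, C7–C8), opening rings A and C together. This leads to the acyclic (R)-diyne A5, in which C3 carries a silylated propargyl arm and an ethynyl ether arm, and to ethynylboronic acid pinacol ester A6 as the C6–C7 unit.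
- Forward key step: Cp*RuCl(cod) would cyclotrimerise A5 with A6 through a ruthenacyclopentadiene. The usual meta relationship between the alkyne substituent and the bulkier diyne terminus would place boron on C7 and silicon on C5, giving A4. Oxidation of C–B, protodesilylation at C5 and removal of the 2′-silyl group would follow.
- In favour: three C–C bonds and two rings form in one neutral step, with no sacrificial carbon and no halide or phthalimide waste. There is no radical lifetime to manage. In these respects it is better than the chosen plan.
- Against: the ynol ether has a hydrogen on C3 and can fragment to a ketene on warming, and its preparation is strongly basic. The ruthenium catalyst may also engage the terminal vinyl group of ring B. Removing silicon from C5, which is meta to both oxygens, needs strong acid that the prenyl ether will not tolerate.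
- Comparison: structurally it builds the most. Mechanistically it trades the radical risk for alkene chemoselectivity and ynol ether stability. It needs three operations after the key step against one, and a longer way to A5, so the total should be longer.

Alternative 3: C3–C1′ and C4–C4a are cut in one operation and ring C stays open. The pieces are the ring B pinacol boronic ester A8 (from 7), vinylmagnesium bromide A9 as C3–C4, and the ring A aryl triflate A10 with chlorine at the future C8a.
- Forward key step: A8 and A9 would form a vinyl boronate complex. With Pd(OAc)2 and MandyPhos the arylpalladium species from A10 would activate the vinyl group, ring B would shift from boron to C3 and ring A would arrive at C4, giving the benzylic boronic ester A7. One-carbon homologation of C–B with retention (C2), oxidation to the primary alcohol, metal-catalysed O1–C8a etherification of the aryl chloride and desilylation would follow.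
- In favour: the catalyst sets C3 while joining three fragments through two C–C bonds, which is more convergent than the one-bond conjugate addition of the chosen plan and is better on that point. No cation or radical arises at C4, so it is equal on the bridging problem. It shares the ring B sequence up to 7.
- Against: the key step closes no ring, and four operations follow it against one. Halide from A9 and the crowded ortho-silyloxy migrating group both work against the coupling. The late C–O coupling needs base, heat and a palladium or copper catalyst beside the aryl prenyl ether, with β-hydride loss from the alkoxide as a competing path.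
- Comparison: on structure and convergence it is the better. On mechanism it is equal. The longest linear sequence should be about equal, but the chosen plan has the simpler endgame.

Key step: step 11

Remark on the chemistry: both phenols are carried as triisopropylsilyl ethers in place of tert-butyldimethylsilyl ethers, because the latter are not expected to survive hydroxide hydrolysis of 14 and loss of the 2′-silyl group would let 15 lactonise; the bond formed, the ring closed and the skeletons of 18 and 19 are unchanged (isoflavan numbering O1, C2, C3, C4, C4a to C8a, C1′ to C6′).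

## Route

Step 1
Reactants: 1 4-bromoresorcinol; 2 prenyl bromide (1-bromo-3-methylbut-2-ene)
Product: 3 2-bromo-5-(3-methylbut-2-enyloxy)phenol
Conditions: 2 (0.95 equiv), K2CO3, acetone, 0 °C to rt
Reagents that add atoms: none
Why: Williamson ether synthesis; the hydroxyl para to bromine should react first because the other one is flanked by bromine, hydrogen-bonded to it and gives the less nucleophilic phenoxide. A slight deficit of 2 holds back the bis-ether.

Step 2
Reactants: 3 2-bromo-5-(3-methylbut-2-enyloxy)phenol
Product: 4 [2-bromo-5-(3-methylbut-2-enyloxy)phenoxy]triisopropylsilane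
Conditions: i-Pr3SiCl, imidazole, DMF, rt to 40 °C
Reagents that add atoms: triisopropylsilyl chloride, CC(C)[Si](Cl)(C(C)C)C(C)C
Why: Imidazole-assisted silylation of the remaining phenol. The triisopropylsilyl group is chosen because it survives the later LiOH and aryllithium steps and its bulk shields the ring position between the two oxygens in step 3.

Step 3
Reactants: 4 [2-bromo-5-(3-methylbut-2-enyloxy)phenoxy]triisopropylsilane
Product: 6 4-bromo-2-(2-methylbut-3-en-2-yl)-5-(triisopropylsilyloxy)phenol, via ortho-dienone 5 (not isolated)
Conditions: PhNEt2, 185 °C, sealed tube, Ar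
Reagents that add atoms: none
Why: Aromatic Claisen rearrangement: the [3,3] shift inverts the prenyl unit to give dienone 5, and tautomerisation restores the arene. The position between the oxygens is shielded by the silyloxy group and disfavoured by a meta donor, and the para position carries bromine, so onward migration has no productive outlet. The amine solvent keeps out acid that would cyclise the product.

Step 4
Reactants: 6 4-bromo-2-(2-methylbut-3-en-2-yl)-5-(triisopropylsilyloxy)phenol; 2 prenyl bromide
Product: 7 [2-bromo-4-(2-methylbut-3-en-2-yl)-5-(3-methylbut-2-enyloxy)phenoxy]triisopropylsilane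
Conditions: 2, K2CO3, acetone, reflux
Reagents that add atoms: none
Why: Williamson ether synthesis on the hindered phenoxide with an unhindered primary allylic bromide. Dry carbonate in acetone leaves the aryl silyl ether intact.

Step 5
Reactants: 7 [2-bromo-4-(2-methylbut-3-en-2-yl)-5-(3-methylbut-2-enyloxy)phenoxy]triisopropylsilane
Product: 10 [5-(2-methylbut-3-en-2-yl)-4-(3-methylbut-2-enyloxy)-2-(triisopropylsilyloxy)phenyl]boronic acid, via aryllithium 8 (not isolated), via lithium triisopropoxyborate 9 (not isolated)
Conditions: B(Oi-Pr)3 (1.5 equiv), then n-BuLi (1.1 equiv), THF/toluene, −78 °C; then dilute HCl to pH 5–6, 0 °C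
Reagents that add atoms: triisopropyl borate, CC(C)OB(OC(C)C)OC(C)C (boron); water, O (hydroxyl oxygens of 10); n-butyllithium, [Li]CCCC (lithium of 8 and 9 only)
Why: Bromine–lithium exchange with in situ trapping: exchange is faster than addition of n-BuLi to the hindered borate, and 8 is captured at once as 9, which mild hydrolysis turns into the boronic acid. Immediate capture at −78 °C and the bulky silyl group suppress the oxygen-to-carbon silyl shift and metalation next to the prenyl ether oxygen.

Step 6
Reactants: 1 4-bromoresorcinol
Product: 11 2-bromo-5-(triisopropylsilyloxy)phenol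
Conditions: i-Pr3SiCl (1.0 equiv), imidazole, CH2Cl2/DMF, −20 to 0 °C
Reagents that add atoms: triisopropylsilyl chloride, CC(C)[Si](Cl)(C(C)C)C(C)C
Why: Sterically controlled monosilylation: the bulky silyl chloride goes to the hydroxyl with no ortho substituent (para to bromine). One equivalent at low temperature limits bis-silylation.

Step 7
Reactants: 11 2-bromo-5-(triisopropylsilyloxy)phenol; 12 methyl (E)-4-bromobut-2-enoate (methyl 4-bromocrotonate)
Product: 13 methyl (E)-4-[2-bromo-5-(triisopropylsilyloxy)phenoxy]but-2-enoate
Conditions: 12, K2CO3, acetone, rt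
Reagents that add atoms: none
Why: Williamson ether synthesis, SN2 at the primary allylic bromide. Mild carbonate at room temperature avoids moving the double bond out of conjugation and leaves the silyl ether alone.

Step 8
Reactants: 10 [5-(2-methylbut-3-en-2-yl)-4-(3-methylbut-2-enyloxy)-2-(triisopropylsilyloxy)phenyl]boronic acid; 13 methyl (E)-4-[2-bromo-5-(triisopropylsilyloxy)phenoxy]but-2-enoate
Product: 14 methyl (3R)-4-[2-bromo-5-(triisopropylsilyloxy)phenoxy]-3-[5-(2-methylbut-3-en-2-yl)-4-(3-methylbut-2-enyloxy)-2-(triisopropylsilyloxy)phenyl]butanoate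
Conditions: 10 (2.5 equiv, in portions), [Rh(OH)((S)-binap)]2 (3 mol % Rh), dioxane/H2O 10:1, 50 °C
Reagents that add atoms: none
Why: Hayashi–Miyaura conjugate addition: the aryl group passes from boron to monovalent rhodium, adds across the (E)-enoate with C1′ going to C3, and water protonates the rhodium enolate. With (S)-BINAP the enoate should bind through its α-si face, the sense that gives (R)-3-arylbutanoates from (E)-crotonates; here that places the aryl group so that C3 is (R). The hydroxo catalyst needs no added base, which limits protodeboronation and leaves the ester, silyl ethers and C–Br bond untouched.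

Step 9
Reactants: 14 methyl (3R)-4-[2-bromo-5-(triisopropylsilyloxy)phenoxy]-3-[5-(2-methylbut-3-en-2-yl)-4-(3-methylbut-2-enyloxy)-2-(triisopropylsilyloxy)phenyl]butanoate
Product: 15 (3R)-4-[2-bromo-5-(triisopropylsilyloxy)phenoxy]-3-[5-(2-methylbut-3-en-2-yl)-4-(3-methylbut-2-enyloxy)-2-(triisopropylsilyloxy)phenyl]butanoic acid
Conditions: LiOH·H2O, THF/H2O 3:1, 0 °C to rt; then 0.5 M HCl to pH 4, 0 °C
Reagents that add atoms: lithium hydroxide, [Li+].[OH-]
Why: Saponification of an unhindered methyl ester; aryl triisopropylsilyl ethers withstand cold aqueous LiOH. C3 is β to the carboxyl group and cannot epimerise by enolisation.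

Step 10
Reactants: 15 (3R)-4-[2-bromo-5-(triisopropylsilyloxy)phenoxy]-3-[5-(2-methylbut-3-en-2-yl)-4-(3-methylbut-2-enyloxy)-2-(triisopropylsilyloxy)phenyl]butanoic acid; 16 N-hydroxyphthalimide
Product: 18 1,3-dioxoisoindolin-2-yl (3R)-4-[2-bromo-5-(triisopropylsilyloxy)phenoxy]-3-[5-(2-methylbut-3-en-2-yl)-4-(3-methylbut-2-enyloxy)-2-(triisopropylsilyloxy)phenyl]butanoate, via O-acylisourea 17 (not isolated)
Conditions: 16, i-PrN=C=Ni-Pr, DMAP (5 mol %), CH2Cl2, 0 °C to rt
Reagents that add atoms: N,N'-diisopropylcarbodiimide, CC(C)N=C=NC(C)C (its atoms are in 17 only; none remain in 18)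
Why: Carbodiimide esterification of Steglich type: the acid adds to the carbodiimide to give 17, and DMAP relays the acyl group to the N-hydroxy group of 16. The 2′-oxygen is still silylated, so the activated acid cannot close to an aryl lactone.

Step 11
Reactants: 18 1,3-dioxoisoindolin-2-yl (3R)-4-[2-bromo-5-(triisopropylsilyloxy)phenoxy]-3-[5-(2-methylbut-3-en-2-yl)-4-(3-methylbut-2-enyloxy)-2-(triisopropylsilyloxy)phenyl]butanoate
Product: 19 (3R)-7-(triisopropylsilyloxy)-3-[5-(2-methylbut-3-en-2-yl)-4-(3-methylbut-2-enyloxy)-2-(triisopropylsilyloxy)phenyl]chromane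
Conditions: NiCl2(dme) (20 mol %), 2,2'-bipyridine (24 mol %), AgNO3 (30 mol %), LiCl, NMP, 18 added slowly to about 5 mM, Mg anode, reticulated vitreous carbon cathode, undivided cell, low constant current, rt, Ar
Reagents that add atoms: none
Why: Nickel-electrocatalytic decarboxylative arylation of a redox-active ester with an aryl bromide, a cross-electrophile coupling established between separate partners and used here in its less common ring-closing mode. The cathode reduces the divalent nickel–bipyridine salt to low-valent nickel, which inserts into the C4a–Br bond; electron transfer to the phthalimide ester (at the silver-coated cathode or from reduced nickel) breaks the N–O bond and expels CO2 and phthalimide anion, leaving the primary C4 radical. The radical is caught by the divalent arylnickel centre of the same molecule to give a seven-membered aryl(alkyl)nickel ring at the trivalent stage, and reductive elimination forms C4–C4a and returns monovalent nickel to the cathode, while the magnesium anode supplies the electrons. Ring C is therefore closed by C(sp3)–C(sp2) reductive elimination from a nickelacycle, formally a six-membered closure onto the ipso carbon C4a, and not by radical attack on the arene. No stereocentre is formed, and C3 keeps its (R) configuration because neither the adjacent radical nor the conditions labilise the C3–H bond. Capture at nickel must outrun hydrogen abstraction from the solvent, further reduction to the carbanion, the 1,2-shift of ring B and intermolecular coupling; the short tether (C3, C2, O1, C8a), slow addition at high dilution and a low current density secure this. Nickel must also choose the C–Br bond over the allylic C–O bond of the prenyl ether, which the much faster insertion into aryl bromides should provide. Because both partners are electrophiles, no basic organometallic reagent meets the silyl ethers and no positive charge develops at C4, so bridging by ring B does not arise.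

Step 12
Reactants: 19 (3R)-7-(triisopropylsilyloxy)-3-[5-(2-methylbut-3-en-2-yl)-4-(3-methylbut-2-enyloxy)-2-(triisopropylsilyloxy)phenyl]chromane
Product: 20 manuifolin D [(3R)-3-[2-hydroxy-5-(2-methylbut-3-en-2-yl)-4-(3-methylbut-2-enyloxy)phenyl]chroman-7-ol]
Conditions: n-Bu4NF (2.5 equiv), AcOH (2.5 equiv), THF, 0 °C to rt
Reagents that add atoms: none
Why: Fluoride cleavage of both aryl silyl ethers, driven by the Si–F bond; acetic acid keeps the electron-rich phenols protonated and away from base and air. The prenyl ether, both alkenes and C3 are inert to these conditions, so the product is the (3R) target.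

## Compound list

1 | 4-bromoresorcinol (4-bromobenzene-1,3-diol) | Oc1ccc(Br)c(O)c1 | starting material
2 | prenyl bromide (1-bromo-3-methylbut-2-ene) | CC(C)=CCBr | starting material
3 | 2-bromo-5-(3-methylbut-2-enyloxy)phenol | Oc1cc(OCC=C(C)C)ccc1Br | intermediate
4 | [2-bromo-5-(3-methylbut-2-enyloxy)phenoxy]triisopropylsilane | CC(C)=CCOc1ccc(Br)c(O[Si](C(C)C)(C(C)C)C(C)C)c1 | intermediate
5 | 4-bromo-6-(2-methylbut-3-en-2-yl)-3-(triisopropylsilyloxy)cyclohexa-2,4-dien-1-one (transient, racemic) | O=C1C=C(O[Si](C(C)C)(C(C)C)C(C)C)C(Br)=CC1C(C)(C)C=C | intermediate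
6 | 4-bromo-2-(2-methylbut-3-en-2-yl)-5-(triisopropylsilyloxy)phenol | Oc1cc(O[Si](C(C)C)(C(C)C)C(C)C)c(Br)cc1C(C)(C)C=C | intermediate
7 | [2-bromo-4-(2-methylbut-3-en-2-yl)-5-(3-methylbut-2-enyloxy)phenoxy]triisopropylsilane | C=CC(C)(C)c1cc(Br)c(O[Si](C(C)C)(C(C)C)C(C)C)cc1OCC=C(C)C | intermediate
8 | [5-(2-methylbut-3-en-2-yl)-4-(3-methylbut-2-enyloxy)-2-(triisopropylsilyloxy)phenyl]lithium | C=CC(C)(C)c1cc([Li])c(O[Si](C(C)C)(C(C)C)C(C)C)cc1OCC=C(C)C | intermediate
9 | lithium triisopropoxy[5-(2-methylbut-3-en-2-yl)-4-(3-methylbut-2-enyloxy)-2-(triisopropylsilyloxy)phenyl]borate | [Li+].C=CC(C)(C)c1cc([B-](OC(C)C)(OC(C)C)OC(C)C)c(O[Si](C(C)C)(C(C)C)C(C)C)cc1OCC=C(C)C | intermediate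
10 | [5-(2-methylbut-3-en-2-yl)-4-(3-methylbut-2-enyloxy)-2-(triisopropylsilyloxy)phenyl]boronic acid | C=CC(C)(C)c1cc(B(O)O)c(O[Si](C(C)C)(C(C)C)C(C)C)cc1OCC=C(C)C | intermediate
11 | 2-bromo-5-(triisopropylsilyloxy)phenol | Oc1cc(O[Si](C(C)C)(C(C)C)C(C)C)ccc1Br | intermediate
12 | methyl (E)-4-bromobut-2-enoate | COC(=O)/C=C/CBr | starting material
13 | methyl (E)-4-[2-bromo-5-(triisopropylsilyloxy)phenoxy]but-2-enoate | COC(=O)/C=C/COc1cc(O[Si](C(C)C)(C(C)C)C(C)C)ccc1Br | intermediate
14 | methyl (3R)-4-[2-bromo-5-(triisopropylsilyloxy)phenoxy]-3-[5-(2-methylbut-3-en-2-yl)-4-(3-methylbut-2-enyloxy)-2-(triisopropylsilyloxy)phenyl]butanoate | C=CC(C)(C)c1cc([C@@H](CC(=O)OC)COc3cc(O[Si](C(C)C)(C(C)C)C(C)C)ccc3Br)c(O[Si](C(C)C)(C(C)C)C(C)C)cc1OCC=C(C)C | intermediate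
15 | (3R)-4-[2-bromo-5-(triisopropylsilyloxy)phenoxy]-3-[5-(2-methylbut-3-en-2-yl)-4-(3-methylbut-2-enyloxy)-2-(triisopropylsilyloxy)phenyl]butanoic acid | C=CC(C)(C)c1cc([C@@H](CC(=O)O)COc3cc(O[Si](C(C)C)(C(C)C)C(C)C)ccc3Br)c(O[Si](C(C)C)(C(C)C)C(C)C)cc1OCC=C(C)C | intermediate
16 | N-hydroxyphthalimide | O=C1c2ccccc2C(=O)N1O | starting material
17 | O-acylisourea from 15 and N,N'-diisopropylcarbodiimide | C=CC(C)(C)c1cc([C@@H](CC(=O)OC(=NC(C)C)NC(C)C)COc3cc(O[Si](C(C)C)(C(C)C)C(C)C)ccc3Br)c(O[Si](C(C)C)(C(C)C)C(C)C)cc1OCC=C(C)C | intermediate
18 | 1,3-dioxoisoindolin-2-yl (3R)-4-[2-bromo-5-(triisopropylsilyloxy)phenoxy]-3-[5-(2-methylbut-3-en-2-yl)-4-(3-methylbut-2-enyloxy)-2-(triisopropylsilyloxy)phenyl]butanoate | C=CC(C)(C)c1cc([C@@H](CC(=O)ON4C(=O)c5ccccc5C4=O)COc3cc(O[Si](C(C)C)(C(C)C)C(C)C)ccc3Br)c(O[Si](C(C)C)(C(C)C)C(C)C)cc1OCC=C(C)C | intermediate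
19 | (3R)-7-(triisopropylsilyloxy)-3-[5-(2-methylbut-3-en-2-yl)-4-(3-methylbut-2-enyloxy)-2-(triisopropylsilyloxy)phenyl]chromane | C=CC(C)(C)c1cc([C@@H]2COc3cc(O[Si](C(C)C)(C(C)C)C(C)C)ccc3C2)c(O[Si](C(C)C)(C(C)C)C(C)C)cc1OCC=C(C)C | intermediate
20 | manuifolin D, (3R)-3-[2-hydroxy-5-(2-methylbut-3-en-2-yl)-4-(3-methylbut-2-enyloxy)phenyl]chroman-7-ol | C=CC(C)(C)c1cc([C@@H]2COc3cc(O)ccc3C2)c(O)cc1OCC=C(C)C | target

## Step count and least certain steps

Total: 12 steps. Longest linear sequence: 10 steps (steps 1 to 5, then 8 to 12); steps 6 and 7 form the ring A branch.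

**Step 11 (key step).** The most likely failure is reduction of the phthalimide ester and escape of the C4 radical before nickel has inserted into the C4a–Br bond. That would end in hydrogen abstraction, radical dimerisation or the 1,2-shift of ring B. The cause is that a bromoarene with two oxygen donors undergoes oxidative addition slowly, while the ester is reduced easily. A second risk is ionisation of the prenyl ether C–O bond by low-valent nickel.

The fallback sets out from 18 and returns at 19. It moves the ring closure from a radical to a two-electron organometallic step. Iododecarboxylation of 18 (LiI, catalytic PPh3, 456 nm light, acetone, rt), in which the radical only has to pick up iodine, would give the primary iodide 1-bromo-2-{[(2R)-3-iodo-2-(ring B aryl)propyl]oxy}-4-(triisopropylsilyloxy)benzene F1. Zinc insertion (Zn dust, LiCl, THF, rt) would give the alkylzinc iodide F2, which is not isolated. An intramolecular Negishi coupling with the C4a–Br bond (Pd(OAc)2, SPhos, THF, 40 °C) would then close ring C to 19.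

**Step 8.** Protodeboronation of the hindered, electron-rich boronic acid may outrun transfer of the aryl group to rhodium, leaving the enoate unconsumed. Face selectivity with a methyl ester may also be incomplete, and this cannot be corrected later because C3 is the only stereocentre.

The fallback sets out from 13 (with 8 from step 5) and returns at 15. Hydrolysis of 13 (LiOH, THF/H2O) would give (E)-4-[2-bromo-5-(triisopropylsilyloxy)phenoxy]but-2-enoic acid F3. Acylation of lithiated (4S)-4-phenyl-1,3-oxazolidin-2-one through the pivaloyl mixed anhydride would give the N-enoyl imide F4. Transmetalation of 8 with MgBr2·OEt2 would give the aryl Grignard reagent F5. Its addition to F4 with CuBr·SMe2 (THF, −40 to −20 °C) should occur anti to the phenyl group of the chelated imide and give the (3R) adduct F6, whose minor diastereomer can be removed. Cleavage with LiOH/H2O2 (0 °C) would give 15.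

**Step 3.** The allyl group may migrate to the position between the two oxygens. The ortho-(1,1-dimethylallyl)phenol may also react further at the reaction temperature, by cyclisation of the phenol onto the alkene, abnormal rearrangement through a spirocyclic dienone, or loss of the allyl group.

The fallback sets out from 4 and returns at 6. The rearrangement is run under acylating conditions (Ac2O, NaOAc, PhNEt2, 185 °C), so that the phenol is intercepted as it forms, as 4-bromo-2-(2-methylbut-3-en-2-yl)-5-(triisopropylsilyloxy)phenyl acetate F7. Brief methanolysis (K2CO3, MeOH, 0 °C) then releases 6 under cold, basic conditions.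

**Step 1.** Alkylation may occur at the wrong hydroxyl or at both, because the two phenols differ only modestly: the one next to bromine is more acidic but more hindered.

The fallback sets out from 1 and returns at 4. It lets bulky silyl groups fix the regiochemistry. Silylation with t-BuMe2SiCl and imidazole at the unhindered hydroxyl would give 2-bromo-5-(tert-butyldimethylsilyloxy)phenol F8. Silylation of the remaining phenol (i-Pr3SiCl, imidazole, DMF) would give the mixed bis-silyl ether [4-bromo-3-(triisopropylsilyloxy)phenoxy](tert-butyl)dimethylsilane F9. Selective removal of the less hindered, more labile silyl group (K2CO3, MeOH, 0 °C to rt) would give 4-bromo-3-(triisopropylsilyloxy)phenol F10. Alkylation with 2 (K2CO3, acetone) then gives 4.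

## Further compounds

F1 | step 11 | 1-bromo-2-{[(2R)-3-iodo-2-[5-(2-methylbut-3-en-2-yl)-4-(3-methylbut-2-enyloxy)-2-(triisopropylsilyloxy)phenyl]propyl]oxy}-4-(triisopropylsilyloxy)benzene | C=CC(C)(C)c1cc([C@@H](CI)COc3cc(O[Si](C(C)C)(C(C)C)C(C)C)ccc3Br)c(O[Si](C(C)C)(C(C)C)C(C)C)cc1OCC=C(C)C
F2 | step 11 | alkylzinc iodide from F1, {(2R)-3-[2-bromo-5-(triisopropylsilyloxy)phenoxy]-2-(ring B aryl)propyl}zinc iodide | C=CC(C)(C)c1cc([C@@H](C[Zn]I)COc3cc(O[Si](C(C)C)(C(C)C)C(C)C)ccc3Br)c(O[Si](C(C)C)(C(C)C)C(C)C)cc1OCC=C(C)C
F3 | step 8 | (E)-4-[2-bromo-5-(triisopropylsilyloxy)phenoxy]but-2-enoic acid | OC(=O)/C=C/COc1cc(O[Si](C(C)C)(C(C)C)C(C)C)ccc1Br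
F4 | step 8 | (4S)-3-{(E)-4-[2-bromo-5-(triisopropylsilyloxy)phenoxy]but-2-enoyl}-4-phenyl-1,3-oxazolidin-2-one | O=C(/C=C/COc1cc(O[Si](C(C)C)(C(C)C)C(C)C)ccc1Br)N2[C@@H](c3ccccc3)COC2=O
F5 | step 8 | [5-(2-methylbut-3-en-2-yl)-4-(3-methylbut-2-enyloxy)-2-(triisopropylsilyloxy)phenyl]magnesium bromide | C=CC(C)(C)c1cc([Mg]Br)c(O[Si](C(C)C)(C(C)C)C(C)C)cc1OCC=C(C)C
F6 | step 8 | (4S)-3-{(3R)-4-[2-bromo-5-(triisopropylsilyloxy)phenoxy]-3-[5-(2-methylbut-3-en-2-yl)-4-(3-methylbut-2-enyloxy)-2-(triisopropylsilyloxy)phenyl]butanoyl}-4-phenyl-1,3-oxazolidin-2-one | C=CC(C)(C)c1cc([C@@H](CC(=O)N4[C@@H](c5ccccc5)COC4=O)COc3cc(O[Si](C(C)C)(C(C)C)C(C)C)ccc3Br)c(O[Si](C(C)C)(C(C)C)C(C)C)cc1OCC=C(C)C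
F7 | step 3 | 4-bromo-2-(2-methylbut-3-en-2-yl)-5-(triisopropylsilyloxy)phenyl acetate | CC(=O)Oc1cc(O[Si](C(C)C)(C(C)C)C(C)C)c(Br)cc1C(C)(C)C=C
F8 | step 1 | 2-bromo-5-(tert-butyldimethylsilyloxy)phenol | Oc1cc(O[Si](C)(C)C(C)(C)C)ccc1Br
F9 | step 1 | [4-bromo-3-(triisopropylsilyloxy)phenoxy](tert-butyl)dimethylsilane | CC(C)(C)[Si](C)(C)Oc1ccc(Br)c(O[Si](C(C)C)(C(C)C)C(C)C)c1
F10 | step 1 | 4-bromo-3-(triisopropylsilyloxy)phenol | Oc1ccc(Br)c(O[Si](C(C)C)(C(C)C)C(C)C)c1
A1 | alternative 1 | (3R)-3-[2-(tert-butyldimethylsilyloxy)-5-(2-methylbut-3-en-2-yl)-4-(3-methylbut-2-enyloxy)phenyl]-2,3,4,4a,5,6-hexahydrochromen-7-one (C4a epimers) | C=CC(C)(C)c1cc([C@@H]2COC3=CC(=O)CCC3C2)c(O[Si](C)(C)C(C)(C)C)cc1OCC=C(C)C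
A2 | alternative 1 | (5R)-5-[2-(tert-butyldimethylsilyloxy)-5-(2-methylbut-3-en-2-yl)-4-(3-methylbut-2-enyloxy)phenyl]oxan-2-one | C=CC(C)(C)c1cc([C@@H]2COC(=O)CC2)c(O[Si](C)(C)C(C)(C)C)cc1OCC=C(C)C
A3 | alternative 1 | methyl vinyl ketone (but-3-en-2-one) | CC(=O)C=C
A4 | alternative 2 | (3R)-isoflavan with pinacolboryl at C7, trimethylsilyl at C5 and tert-butyldimethylsilyl on O2′ | C=CC(C)(C)c1cc([C@@H]2COc3cc(B4OC(C)(C)C(C)(C)O4)cc([Si](C)(C)C)c3C2)c(O[Si](C)(C)C(C)(C)C)cc1OCC=C(C)C
A5 | alternative 2 | (R)-diyne: ring B aryl (O2′ tert-butyldimethylsilyl) on a carbon bearing CH2–C≡C–SiMe3 and CH2–O–C≡CH | C=CC(C)(C)c1cc([C@@H](CC#C[Si](C)(C)C)COC#C)c(O[Si](C)(C)C(C)(C)C)cc1OCC=C(C)C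
A6 | alternative 2 | ethynylboronic acid pinacol ester | C#CB1OC(C)(C)C(C)(C)O1
A7 | alternative 3 | 2-[(1R)-1-(ring B aryl, O2′ tert-butyldimethylsilyl)-2-[4-(tert-butyldimethylsilyloxy)-2-chlorophenyl]ethyl]-4,4,5,5-tetramethyl-1,3,2-dioxaborolane | C=CC(C)(C)c1cc([C@@H](Cc3ccc(O[Si](C)(C)C(C)(C)C)cc3Cl)B4OC(C)(C)C(C)(C)O4)c(O[Si](C)(C)C(C)(C)C)cc1OCC=C(C)C
A8 | alternative 3 | 2-[2-(tert-butyldimethylsilyloxy)-5-(2-methylbut-3-en-2-yl)-4-(3-methylbut-2-enyloxy)phenyl]-4,4,5,5-tetramethyl-1,3,2-dioxaborolane | C=CC(C)(C)c1cc(B2OC(C)(C)C(C)(C)O2)c(O[Si](C)(C)C(C)(C)C)cc1OCC=C(C)C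
A9 | alternative 3 | vinylmagnesium bromide | C=C[Mg]Br
A10 | alternative 3 | 4-(tert-butyldimethylsilyloxy)-2-chlorophenyl trifluoromethanesulfonate | O=S(=O)(Oc1ccc(O[Si](C)(C)C(C)(C)C)cc1Cl)C(F)(F)F
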